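Rings: A methoxy ring, B middle, C acid ring; in each, C1 bears the carbonyl, C2 and C4 the oxygens, C6 the methyl. Ring B is an orsellinate esterified at C1 by the ring C C4 oxygen, i.e. the aldol fold of an aryl 3,5,7-trioxooctanoate, so that ester C–O bond and the ring B C1–C6 bond are disconnected to the acylketene stored in diketo-dioxinone 6. Heated with benzyl orsellinate 8, 6 releases the ketene, the non-chelated ring C C4–OH captures it, and the triketo ester cyclizes and aromatizes in the same flask, leaving ring B C4–OH free for ring A. Ring C C2–OH needs no protection: its hydrogen bond to the ester masks it.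

Key step: step 4

Remark: ring C enters with its C2–OH free; the hydrogen bond to the ortho ester carbonyl is assumed to keep this hydroxyl out of the ketene capture (step 4) and out of the later acylation (step 8), as is usual for orsellinate esters, which makes the phenol partner a one-step compound.

Step 1
Reactants: 1 2,2,6-trimethyl-4H-1,3-dioxin-4-one; 2 1-acetylimidazole
Product: 4 2,2-dimethyl-6-(2-oxopropyl)-4H-1,3-dioxin-4-one, via lithium dienolate 3 (not isolated)
Conditions: 1 (2 equiv.), LiN(iPr)2 (2 equiv.), THF, −78 °C; then 2 (1 equiv.), −78 → −40 °C; aq. HCl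
Reagents that add atoms: none
Why: γ-Deprotonation of the vinylogous ester gives dienolate 3, which should be C-acylated at its exocyclic carbon by the acyl imidazole (vinylogous crossed Claisen condensation), the second equivalent of 3 taking up the acidic proton of the β-keto product.

Step 2
Reactants: 4 2,2-dimethyl-6-(2-oxopropyl)-4H-1,3-dioxin-4-one; 2 1-acetylimidazole
Product: 6 2,2-dimethyl-6-(2,4-dioxopentyl)-4H-1,3-dioxin-4-one, via dilithium dienolate 5 (not isolated)
Conditions: 4 (2 equiv.), LiN(iPr)2 (4 equiv.), THF, −78 °C; then 2 (1 equiv.), −78 → −20 °C; aq. HCl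
Reagents that add atoms: none
Why: Double deprotonation gives dianion 5, whose last-formed and most nucleophilic terminal carbon should attack the acyl imidazole (Claisen-type γ-acylation of a 1,3-dicarbonyl dianion), so the chain grows linearly while the excess dianion neutralizes the acidic 1,3-diketone formed.

Step 3
Reactants: 7 orsellinic acid (2,4-dihydroxy-6-methylbenzoic acid)
Product: 8 benzyl 2,4-dihydroxy-6-methylbenzoate (benzyl orsellinate)
Conditions: BnBr (1.05 equiv.), KHCO3, DMF, rt
Reagents that add atoms: benzyl bromide, BrCc1ccccc1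
Why: Hydrogencarbonate ionizes only the carboxylic acid, so SN2 alkylation of the carboxylate by benzyl bromide (carboxylate O-alkylation) should give the ester with both phenols untouched, at a temperature at which the acid does not decarboxylate.

Step 4
Reactants: 6 2,2-dimethyl-6-(2,4-dioxopentyl)-4H-1,3-dioxin-4-one; 8 benzyl 2,4-dihydroxy-6-methylbenzoate
Product: 12 benzyl 4-[(2,4-dihydroxy-6-methylbenzoyl)oxy]-2-hydroxy-6-methylbenzoate, via acylketene 9 (not isolated), via triketo aryl ester 10 (not isolated), via cyclic aldol 11 (not isolated)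
Conditions: 8 (2 equiv.), PhMe, 110 °C (6 added slowly); cool, Et3N, CH2Cl2, 0 °C → rt; then TFA, rt
Reagents that add atoms: none
Why: Retro-[4+2] loss of acetone from 6 at 110 °C gives acylketene 9, and O–H addition of the non-chelated ring C C4–OH of 8 across its C=C=O unit forms the phenol oxygen–acyl carbon bond of triketo aryl ester 10. Triethylamine then enolizes 10 and chain C2 (future ring B C1) adds to the C7 ketone (future C6) in a six-membered 6-(enolendo)-exo-trig aldol closure to give 11, which loses water under acid and tautomerizes to the aromatic ring B, so that the ring B C1–C6 bond and the ring itself are made in the same flask. The closest known reaction type is the dioxinone thermolysis, hydroxyl trapping and aldol aromatization sequence to resorcylate esters, together with the formation of aryl acetoacetates from dioxinones and phenols. No stereocentre survives, since the two of 11 are erased on aromatization. Two selectivities are needed: capture at C4–OH and not at C2–OH of 8, secured by the hydrogen bond of C2–OH to the ester carbonyl and by the excess of 8 that outruns self-capture of the ketene by its own enol, and aldol closure in preference to Claisen closure or lactonization with loss of the aryloxide, secured by a weak amine base at low temperature in a non-nucleophilic solvent with acid added only after cyclization. The ring is born with C2–OH chelated to the new ester and C4–OH free, which is the differentiation step 8 relies on.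

Step 5
Reactants: 7 orsellinic acid
Product: 13 benzyl 4-(benzyloxy)-2-hydroxy-6-methylbenzoate
Conditions: BnBr (2.05 equiv.), K2CO3, DMF, rt
Reagents that add atoms: benzyl bromide, BrCc1ccccc1
Why: Carbonate ionizes the acid and the non-chelated C4 phenol far more readily than the C2 phenol, which is held in a hydrogen bond to the carbonyl, so two equivalents of benzyl bromide should give the ester and the C4 ether only (carboxylate alkylation plus Williamson etherification).

Step 6
Reactants: 13 benzyl 4-(benzyloxy)-2-hydroxy-6-methylbenzoate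
Product: 14 benzyl 4-(benzyloxy)-2-methoxy-6-methylbenzoate
Conditions: MeI, K2CO3, DMF, 50 °C
Reagents that add atoms: iodomethane, CI
Why: With the other acidic sites capped, the chelated C2 phenol should be methylated under more forcing Williamson conditions (iodomethane in warm DMF).

Step 7
Reactants: 14 benzyl 4-(benzyloxy)-2-methoxy-6-methylbenzoate
Product: 15 4-(benzyloxy)-2-methoxy-6-methylbenzoic acid
Conditions: KOH, DMSO–H2O, 80 °C; then aq. HCl, 0 °C
Reagents that add atoms: potassium hydroxide, [K+].[OH-]
Why: Saponification of the di-ortho-substituted benzyl ester by acyl–oxygen cleavage needs poorly solvated hydroxide in hot aqueous DMSO, to which both aryl ethers are inert, and cold acidification should release the acid without decarboxylation.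

Step 8
Reactants: 12 benzyl 4-[(2,4-dihydroxy-6-methylbenzoyl)oxy]-2-hydroxy-6-methylbenzoate; 15 4-(benzyloxy)-2-methoxy-6-methylbenzoic acid
Product: 17 benzyl 4-[(4-{[4-(benzyloxy)-2-methoxy-6-methylbenzoyl]oxy}-2-hydroxy-6-methylbenzoyl)oxy]-2-hydroxy-6-methylbenzoate, via mixed anhydride 16 (not isolated)
Conditions: 15 (1.1 equiv.), TFAA, PhMe, rt; aq. NaHCO3 work-up
Reagents that add atoms: none
Why: The mixed anhydride 16, an acylium-type donor suited to di-ortho-substituted benzoic acids, should acylate only ring B C4–OH, the one phenol of 12 not held in a hydrogen bond to an ester carbonyl, and transient aryl trifluoroacetates are lost on bicarbonate work-up (trifluoroacetic anhydride-mediated depside esterification).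

Step 9
Reactants: 17 benzyl 4-[(4-{[4-(benzyloxy)-2-methoxy-6-methylbenzoyl]oxy}-2-hydroxy-6-methylbenzoyl)oxy]-2-hydroxy-6-methylbenzoate
Product: 18 umbilicaric acid
Conditions: H2 (1 atm), Pd/C, EtOAc–THF, rt
Reagents that add atoms: none
Why: Hydrogenolysis over palladium on carbon should cleave the benzyl ester and the benzyl aryl ether to toluene while the two aryl ester links, the methyl ether and the arene rings stay intact at room temperature.

Compound list
1 | 2,2,6-trimethyl-4H-1,3-dioxin-4-one | CC1=CC(=O)OC(C)(C)O1 | starting material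
2 | 1-acetylimidazole | CC(=O)n1ccnc1 | starting material
3 | lithium dienolate of 1, lithium 2,2-dimethyl-6-methylidene-6H-1,3-dioxin-4-olate (not isolated) | C=C1C=C(O[Li])OC(C)(C)O1 | intermediate
4 | 2,2-dimethyl-6-(2-oxopropyl)-4H-1,3-dioxin-4-one | CC(=O)CC1=CC(=O)OC(C)(C)O1 | intermediate
5 | dilithium dienolate of 4 (not isolated) | C=C(O[Li])C=C1C=C(O[Li])OC(C)(C)O1 | intermediate
6 | 2,2-dimethyl-6-(2,4-dioxopentyl)-4H-1,3-dioxin-4-one | CC(=O)CC(=O)CC1=CC(=O)OC(C)(C)O1 | intermediate
7 | orsellinic acid (2,4-dihydroxy-6-methylbenzoic acid) | Cc1cc(O)cc(O)c1C(=O)O | starting material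
8 | benzyl 2,4-dihydroxy-6-methylbenzoate (benzyl orsellinate) | Cc1cc(O)cc(O)c1C(=O)OCc1ccccc1 | intermediate
9 | acylketene, oct-1-ene-1,3,5,7-tetrone (not isolated) | CC(=O)CC(=O)CC(=O)C=C=O | intermediate
10 | benzyl 2-hydroxy-6-methyl-4-[(3,5,7-trioxooctanoyl)oxy]benzoate (not isolated) | CC(=O)CC(=O)CC(=O)CC(=O)Oc1cc(C)c(C(=O)OCc2ccccc2)c(O)c1 | intermediate
11 | benzyl 2-hydroxy-4-[(2-hydroxy-2-methyl-4,6-dioxocyclohexane-1-carbonyl)oxy]-6-methylbenzoate, diastereomer mixture (not isolated) | CC1(O)CC(=O)CC(=O)C1C(=O)Oc1cc(C)c(C(=O)OCc2ccccc2)c(O)c1 | intermediate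
12 | benzyl 4-[(2,4-dihydroxy-6-methylbenzoyl)oxy]-2-hydroxy-6-methylbenzoate | Cc1cc(O)cc(O)c1C(=O)Oc1cc(C)c(C(=O)OCc2ccccc2)c(O)c1 | intermediate
13 | benzyl 4-(benzyloxy)-2-hydroxy-6-methylbenzoate | Cc1cc(OCc2ccccc2)cc(O)c1C(=O)OCc1ccccc1 | intermediate
14 | benzyl 4-(benzyloxy)-2-methoxy-6-methylbenzoate | COc1cc(OCc2ccccc2)cc(C)c1C(=O)OCc1ccccc1 | intermediate
15 | 4-(benzyloxy)-2-methoxy-6-methylbenzoic acid | COc1cc(OCc2ccccc2)cc(C)c1C(=O)O | intermediate
16 | 4-(benzyloxy)-2-methoxy-6-methylbenzoic trifluoroacetic anhydride (not isolated) | COc1cc(OCc2ccccc2)cc(C)c1C(=O)OC(=O)C(F)(F)F | intermediate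
17 | benzyl 4-[(4-{[4-(benzyloxy)-2-methoxy-6-methylbenzoyl]oxy}-2-hydroxy-6-methylbenzoyl)oxy]-2-hydroxy-6-methylbenzoate | COc1cc(OCc2ccccc2)cc(C)c1C(=O)Oc1cc(C)c(C(=O)Oc2cc(C)c(C(=O)OCc3ccccc3)c(O)c2)c(O)c1 | intermediate
18 | umbilicaric acid | COc1cc(O)cc(C)c1C(=O)Oc1cc(C)c(C(=O)Oc2cc(C)c(C(=O)O)c(O)c2)c(O)c1 | target

Total step count: 9. Longest linear sequence: 5 steps (steps 1, 2, 4, 8, 9; the ring A branch, steps 5, 6, 7, 8, 9, is equally long).

Steps most likely to fail

Step 4. The ketene may be consumed by its own enol oxygen (closure to a pyranone) or by dimerization before the weakly nucleophilic phenol adds. Under base, Claisen closure or lactonization with loss of the aryloxide may outrun the aldol closure, and capture may stray to the chelated hydroxyl. The fallback builds ring B from orsellinic acid instead of folding it, setting out from 7 and 8 and coming back at 12. Exhaustive benzylation of 7 (BnBr, K2CO3, DMF) would give benzyl 2,4-bis(benzyloxy)-6-methylbenzoate F1. Saponification as in step 7 would give 2,4-bis(benzyloxy)-6-methylbenzoic acid F2. Condensation of F2 with 8 by TFAA in PhMe would give benzyl 4-{[2,4-bis(benzyloxy)-6-methylbenzoyl]oxy}-2-hydroxy-6-methylbenzoate F3. Hydrogenolysis over Pd/C would give lecanoric acid F4, whose carboxyl alone would be re-benzylated with BnBr and KHCO3 in DMF to return to 12.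

Step 2. Proton exchange between the dianion and the acidic product may stall the acylation, and O-acylation or acylation at the internal carbon may compete. The fallback replaces dianion chemistry by soft enolization of a keto ester, setting out from 1 and coming back at 6. Dienolate 3 would be acylated with allyl 3-chloro-3-oxopropanoate F5 (from commercial mono-allyl malonate and oxalyl chloride) to give allyl 4-(2,2-dimethyl-4-oxo-4H-1,3-dioxin-6-yl)-3-oxobutanoate F6. MgCl2, pyridine and acetyl chloride would C-acetylate the carbon between ketone and allyl ester to give allyl 2-acetyl-4-(2,2-dimethyl-4-oxo-4H-1,3-dioxin-6-yl)-3-oxobutanoate F7. Pd(PPh3)4 with morpholine would then remove the allyl group, and the freed β-keto acid would lose carbon dioxide to give 6.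

Step 8. Acylation may spread to a chelated hydroxyl, the trifluoroacetic acid formed may promote acyl exchange between the depside esters, and the di-ortho-substituted acid may react sluggishly with the three-phenol substrate. The fallback changes the order of assembly (rings A and B joined first, ring C last), setting out from 15 (with 7 and 8) and coming back at 17. Orsellinic acid 7 with allyl bromide and KHCO3 in DMF would give allyl 2,4-dihydroxy-6-methylbenzoate F8. Condensation of F8 with 15 by TFAA in PhMe, on a substrate with a single non-chelated phenol, would give allyl 4-{[4-(benzyloxy)-2-methoxy-6-methylbenzoyl]oxy}-2-hydroxy-6-methylbenzoate F9. Pd(PPh3)4 with morpholine would release 4-{[4-(benzyloxy)-2-methoxy-6-methylbenzoyl]oxy}-2-hydroxy-6-methylbenzoic acid F10, which would be esterified with the C4–OH of 8 by DCC in PhMe to give 17.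

Further compounds
F1 | step 4 | benzyl 2,4-bis(benzyloxy)-6-methylbenzoate | Cc1cc(OCc2ccccc2)cc(OCc2ccccc2)c1C(=O)OCc1ccccc1
F2 | step 4 | 2,4-bis(benzyloxy)-6-methylbenzoic acid | Cc1cc(OCc2ccccc2)cc(OCc2ccccc2)c1C(=O)O
F3 | step 4 | benzyl 4-{[2,4-bis(benzyloxy)-6-methylbenzoyl]oxy}-2-hydroxy-6-methylbenzoate | Cc1cc(OCc2ccccc2)cc(OCc2ccccc2)c1C(=O)Oc1cc(C)c(C(=O)OCc2ccccc2)c(O)c1
F4 | step 4 | lecanoric acid, 4-[(2,4-dihydroxy-6-methylbenzoyl)oxy]-2-hydroxy-6-methylbenzoic acid | Cc1cc(O)cc(O)c1C(=O)Oc1cc(C)c(C(=O)O)c(O)c1
F5 | step 2 | allyl 3-chloro-3-oxopropanoate | C=CCOC(=O)CC(=O)Cl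
F6 | step 2 | allyl 4-(2,2-dimethyl-4-oxo-4H-1,3-dioxin-6-yl)-3-oxobutanoate | C=CCOC(=O)CC(=O)CC1=CC(=O)OC(C)(C)O1
F7 | step 2 | allyl 2-acetyl-4-(2,2-dimethyl-4-oxo-4H-1,3-dioxin-6-yl)-3-oxobutanoate | C=CCOC(=O)C(C(C)=O)C(=O)CC1=CC(=O)OC(C)(C)O1
F8 | step 8 | allyl 2,4-dihydroxy-6-methylbenzoate | Cc1cc(O)cc(O)c1C(=O)OCC=C
F9 | step 8 | allyl 4-{[4-(benzyloxy)-2-methoxy-6-methylbenzoyl]oxy}-2-hydroxy-6-methylbenzoate | COc1cc(OCc2ccccc2)cc(C)c1C(=O)Oc1cc(C)c(C(=O)OCC=C)c(O)c1
F10 | step 8 | 4-{[4-(benzyloxy)-2-methoxy-6-methylbenzoyl]oxy}-2-hydroxy-6-methylbenzoic acid | COc1cc(OCc2ccccc2)cc(C)c1C(=O)Oc1cc(C)c(C(=O)O)c(O)c1
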